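**Plan**

- Retrosynthesis: the two phenolic MOM ethers come off last. The piperidine is opened at C5–C6 (with the C4–H bond). Then the C3–O veratrate, the chromone C8–vinyl bond, the N–CH2 bond and the carbinol–alkyne bond of the chain are cut.
- Forward: an amino ynone chain is built from a silylmethylamine, a chloro Weinreb amide and an acetylide. The chromone ring is made by Kostanecki–Robinson synthesis and iodinated at C8. Stille coupling joins the two, the alcohol is veratroylated, and the piperidine ring is closed last.
- Stereochemistry: C3 comes from Noyori asymmetric transfer hydrogenation of the ynone. C4 is set during ring closure by hydrogen-atom transfer anti to the C3 veratrate.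
- Enabling feature: piperidine C6 is an N–CH2 carbon separated from benzylic C4 only by C5. An α-amino radical at C6 can therefore add to C5 of a C4=C5 1,1-disubstituted styrene, closing ring N1–C2–C3–C4–C5–C6 and leaving a benzylic radical at C4 next to the C3 ester.

Key step: step 11

Assumption: iodination of the 5,7-bis(methoxymethyl) ether 11 is taken to occur at C8, as is the rule for 5,7-dialkoxychromones and -flavones; the position would be checked by HMBC/NOE before the coupling.

**Route**

Step 1
Reactants: 1 N-methyl-1-(trimethylsilyl)methanamine; 2 2-chloro-N-methoxy-N-methylacetamide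
Product: 3 N-methoxy-N-methyl-2-[methyl(trimethylsilylmethyl)amino]acetamide
Conditions: K2CO3, NaI (cat.), MeCN, 50 °C
Reagents that add atoms: none
Why: SN2 N-alkylation of the secondary amine by the α-chloro amide (iodide-assisted, Finkelstein exchange in situ) should stop at the hindered tertiary amine; no stereocentre is formed.

Step 2
Reactants: 3 N-methoxy-N-methyl-2-[methyl(trimethylsilylmethyl)amino]acetamide
Product: 4 1-[methyl(trimethylsilylmethyl)amino]-4-(trimethylsilyl)but-3-yn-2-one
Conditions: ethynyltrimethylsilane, n-BuLi, THF, −78 °C; then 3, −78 to 0 °C; aq. NH4Cl at −78 °C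
Reagents that add atoms: ethynyltrimethylsilane, C#C[Si](C)(C)C (as its lithium acetylide)
Why: Weinreb ketone synthesis, in which the acetylide adds once to give a chelated tetrahedral intermediate that releases the ynone only on cold quench, while the aminomethyl C(sp3)–Si bond is inert to the acetylide.

Step 3
Reactants: 4 1-[methyl(trimethylsilylmethyl)amino]-4-(trimethylsilyl)but-3-yn-2-one
Product: 5 (2S)-1-[methyl(trimethylsilylmethyl)amino]-4-(trimethylsilyl)but-3-yn-2-ol
Conditions: Ru[(R,R)-TsNCH(Ph)CH(Ph)NH](η6-p-cymene) (1 mol%), i-PrOH, 25 °C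
Reagents that add atoms: none
Why: Noyori asymmetric transfer hydrogenation of an α,β-acetylenic ketone, in which the alkynyl group takes the place of the aryl group of an aryl ketone in the outer-sphere transition state, so the (R,R)-catalyst should give the (2S)-carbinol (the future C3) under base-free conditions that spare the ynone and both silyl groups.

Step 4
Reactants: 5 (2S)-1-[methyl(trimethylsilylmethyl)amino]-4-(trimethylsilyl)but-3-yn-2-ol
Product: 6 (2S)-1-[methyl(trimethylsilylmethyl)amino]but-3-yn-2-ol
Conditions: K2CO3 (cat.), MeOH, 0 °C to rt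
Reagents that add atoms: none
Why: Methoxide-catalysed protodesilylation cleaves only the alkynyl C(sp)–Si bond, because the aminomethyl C(sp3)–Si bond offers no stabilised carbanion, and the carbinol centre is not touched.

Step 5
Reactants: 6 (2S)-1-[methyl(trimethylsilylmethyl)amino]but-3-yn-2-ol
Product: 7 (2R)-1-[methyl(trimethylsilylmethyl)amino]-3-(tributylstannyl)but-3-en-2-ol
Conditions: Bu3SnH, Mo(CO)3(CNt-Bu)3 (5 mol%), hydroquinone, THF, 55 °C
Reagents that add atoms: tributyltin hydride, CCCC[SnH](CCCC)CCCC
Why: Molybdenum-catalysed hydrostannation of terminal propargylic alcohols places tin on the internal (α) carbon and so gives the 1,1-disubstituted vinylstannane; the stereocentre is unchanged in space and its descriptor becomes R only because tin raises the CIP rank of the vinyl carbon.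

Step 6
Reactants: 8 2,4,6-trihydroxyacetophenone
Product: 10 5,7-dihydroxy-2-methylchromen-4-one (noreugenin), via 3-acetyl-5,7-diacetoxy-2-methylchromen-4-one 9 (not isolated)
Conditions: Ac2O, NaOAc, reflux; evaporate; then aq. Na2CO3, reflux; HCl to pH 4
Reagents that add atoms: acetic anhydride, CC(=O)OC(C)=O
Why: Kostanecki–Robinson reaction, in which O-acetylation, acyl transfer to the ketone methyl group and cyclodehydration build the 2-methylchromone as its 3-acetyl diacetate, after which hot aqueous carbonate removes the 3-acetyl group by retro-Claisen cleavage together with both phenolic acetates.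

Step 7
Reactants: 10 5,7-dihydroxy-2-methylchromen-4-one
Product: 11 5,7-bis(methoxymethoxy)-2-methylchromen-4-one
Conditions: NaH, MOMCl, DMF, 0 °C to rt
Reagents that add atoms: chloromethyl methyl ether, COCCl
Why: Williamson-type O-alkylation of both phenoxides (the chelated 5-hydroxyl needs full deprotonation by NaH) gives a bis-MOM ether that should tolerate the organometallic, acylation and photoredox steps ahead.

Step 8
Reactants: 11 5,7-bis(methoxymethoxy)-2-methylchromen-4-one
Product: 12 8-iodo-5,7-bis(methoxymethoxy)-2-methylchromen-4-one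
Conditions: NIS, DMF, 0 °C to rt, dark
Reagents that add atoms: N-iodosuccinimide, O=C1CCC(=O)N1I
Why: Electrophilic aromatic iodination is expected at C8, which is para to the 5-alkoxy group, ortho to the 7-alkoxy group and less hindered than C6, and neutral NIS spares the acid-labile 5-MOM ether.

Step 9
Reactants: 7 (2R)-1-[methyl(trimethylsilylmethyl)amino]-3-(tributylstannyl)but-3-en-2-ol; 12 8-iodo-5,7-bis(methoxymethoxy)-2-methylchromen-4-one
Product: 13 (2S)-3-[5,7-bis(methoxymethoxy)-2-methyl-4-oxochromen-8-yl]-1-[methyl(trimethylsilylmethyl)amino]but-3-en-2-ol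
Conditions: Pd(PPh3)4 (10 mol%), CuCl, LiCl, DMSO, 60 °C
Reagents that add atoms: none
Why: Stille coupling with CuCl/LiCl acceleration, the variant developed for 1-substituted vinylstannanes and congested partners, should join chromone C8 to the internal vinyl carbon without fluoride, base or acid, so the aminomethylsilane, the MOM ethers and the free carbinol survive and the stereocentre is untouched.

Step 10
Reactants: 13 (2S)-3-[5,7-bis(methoxymethoxy)-2-methyl-4-oxochromen-8-yl]-1-[methyl(trimethylsilylmethyl)amino]but-3-en-2-ol; 14 3,4-dimethoxybenzoyl chloride (veratroyl chloride)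
Product: 15 (2S)-3-[5,7-bis(methoxymethoxy)-2-methyl-4-oxochromen-8-yl]-1-[methyl(trimethylsilylmethyl)amino]but-3-en-2-yl 3,4-dimethoxybenzoate
Conditions: Et3N, DMAP (cat.), CH2Cl2, 0 °C to rt
Reagents that add atoms: none
Why: DMAP-catalysed acylation of the secondary allylic alcohol by the acid chloride (nucleophilic catalysis) gives the veratrate with retention at carbon, and the MOM-protected phenols can neither compete nor transfer acyl groups.

Step 11
Reactants: 15 (2S)-3-[5,7-bis(methoxymethoxy)-2-methyl-4-oxochromen-8-yl]-1-[methyl(trimethylsilylmethyl)amino]but-3-en-2-yl 3,4-dimethoxybenzoate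
Product: 16 (3S,4R)-4-[5,7-bis(methoxymethoxy)-2-methyl-4-oxochromen-8-yl]-1-methylpiperidin-3-yl 3,4-dimethoxybenzoate
Conditions: 4CzIPN (2 mol%), 2,4,6-triisopropylbenzenethiol (20 mol%), MeCN/MeOH 4:1 (0.01 M), blue LEDs (450 nm), 25 °C, argon
Reagents that add atoms: none
Why: Photoexcited 4CzIPN oxidises the tertiary amine to its radical cation, methanol removes the trimethylsilyl group so that the radical sits only on the former silylmethyl carbon (C6), this radical adds 6-endo-trig to the unsubstituted alkene terminus C5 and closes the piperidine, and the thiol then gives hydrogen to benzylic C4 while the thiyl radical is returned to thiol by the reduced photocatalyst and a proton. The closest known reactions are the photoinduced electron-transfer cyclisations of α-silylamines onto tethered alkenes and the photoredox/thiol hydroaminoalkylation of styrenes. The 6-endo mode is preferred over 5-exo because attack at C5 meets no substituent and gives a benzylic radical, whereas attack at C4 would build a quaternary centre and a primary radical. The new stereocentre C4 is set by substrate control: strain against the twisted, di-ortho-substituted chromone pushes the C3 veratrate axial and the thiol delivers hydrogen to the face anti to it, leaving the aryl group equatorial and cis to the ester (3S,4R). C3 is carried through unchanged because no ionic or enolisable path reaches it. The step needs regiocontrol of radical formation (secured by the silyl group), 6-endo selectivity (secured by the aryl group on C4) and hydrogen transfer fast enough that the C4 radical is not reduced to an anion able to expel the veratrate (secured by the arenethiol).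

Step 12
Reactants: 16 (3S,4R)-4-[5,7-bis(methoxymethoxy)-2-methyl-4-oxochromen-8-yl]-1-methylpiperidin-3-yl 3,4-dimethoxybenzoate
Product: 17 chrotacumine D
Conditions: 3 M aq. HCl, THF, 45 °C; then aq. NaHCO3
Reagents that add atoms: none
Why: Acid-catalysed hydrolysis of the two aryl MOM acetals proceeds well below the conditions that hydrolyse a secondary alkyl benzoate, and the protonated amine and both stereocentres are inert, so the free 5,7-diphenol should result after neutralisation.

**Compound list**

1 | N-methyl-1-(trimethylsilyl)methanamine | CNC[Si](C)(C)C | starting material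
2 | 2-chloro-N-methoxy-N-methylacetamide | CON(C)C(=O)CCl | starting material
3 | N-methoxy-N-methyl-2-[methyl(trimethylsilylmethyl)amino]acetamide | CON(C)C(=O)CN(C)C[Si](C)(C)C | intermediate
4 | 1-[methyl(trimethylsilylmethyl)amino]-4-(trimethylsilyl)but-3-yn-2-one | C[Si](C)(C)CN(C)CC(=O)C#C[Si](C)(C)C | intermediate
5 | (2S)-1-[methyl(trimethylsilylmethyl)amino]-4-(trimethylsilyl)but-3-yn-2-ol | C[Si](C)(C)CN(C)C[C@@H](O)C#C[Si](C)(C)C | intermediate
6 | (2S)-1-[methyl(trimethylsilylmethyl)amino]but-3-yn-2-ol | C[Si](C)(C)CN(C)C[C@@H](O)C#C | intermediate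
7 | (2R)-1-[methyl(trimethylsilylmethyl)amino]-3-(tributylstannyl)but-3-en-2-ol | C[Si](C)(C)CN(C)C[C@@H](O)C(=C)[Sn](CCCC)(CCCC)CCCC | intermediate
8 | 2,4,6-trihydroxyacetophenone | CC(=O)c1c(O)cc(O)cc1O | starting material
9 | 3-acetyl-5,7-diacetoxy-2-methylchromen-4-one | Cc1oc2cc(OC(C)=O)cc(OC(C)=O)c2c(=O)c1C(C)=O | intermediate
10 | 5,7-dihydroxy-2-methylchromen-4-one (noreugenin) | Cc1cc(=O)c2c(O)cc(O)cc2o1 | intermediate
11 | 5,7-bis(methoxymethoxy)-2-methylchromen-4-one | COCOc1cc(OCOC)c2c(=O)cc(C)oc2c1 | intermediate
12 | 8-iodo-5,7-bis(methoxymethoxy)-2-methylchromen-4-one | COCOc1cc(OCOC)c2c(=O)cc(C)oc2c1I | intermediate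
13 | (2S)-3-[5,7-bis(methoxymethoxy)-2-methyl-4-oxochromen-8-yl]-1-[methyl(trimethylsilylmethyl)amino]but-3-en-2-ol | C[Si](C)(C)CN(C)C[C@@H](O)C(=C)c1c(OCOC)cc(OCOC)c2c(=O)cc(C)oc12 | intermediate
14 | 3,4-dimethoxybenzoyl chloride (veratroyl chloride) | COc1ccc(cc1OC)C(Cl)=O | starting material
15 | (2S)-3-[5,7-bis(methoxymethoxy)-2-methyl-4-oxochromen-8-yl]-1-[methyl(trimethylsilylmethyl)amino]but-3-en-2-yl 3,4-dimethoxybenzoate | C[Si](C)(C)CN(C)C[C@@H](OC(=O)c1ccc(OC)c(OC)c1)C(=C)c1c(OCOC)cc(OCOC)c2c(=O)cc(C)oc12 | intermediate
16 | (3S,4R)-4-[5,7-bis(methoxymethoxy)-2-methyl-4-oxochromen-8-yl]-1-methylpiperidin-3-yl 3,4-dimethoxybenzoate | COc1ccc(cc1OC)C(=O)O[C@@H]1CN(C)CC[C@@H]1c1c(OCOC)cc(OCOC)c2c(=O)cc(C)oc12 | intermediate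
17 | chrotacumine D, (3S,4R)-4-(5,7-dihydroxy-2-methyl-4-oxochromen-8-yl)-1-methylpiperidin-3-yl 3,4-dimethoxybenzoate | COc1ccc(C(=O)O[C@@H]2CN(C)CC[C@@H]2c2c(O)cc(O)c3c(=O)cc(C)oc23)cc1OC | target

**Step count**

Total: 12 steps (step 6 is a telescoped two-stage operation). Longest linear sequence: 9 steps (steps 1–5 and 9–12).

**Steps most likely to fail**

1. Step 11 (radical ring closure). Three processes could spoil it: hydrogen transfer to the α-amino radical before it cyclises; reduction of the C4 radical to an anion followed by loss of the veratrate; and weak facial bias in the hydrogen transfer. The fallback moves the esterification behind the ring closure and carries the C3 oxygen as a silyl ether, which cannot leave as an anion and is a larger axial shield.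
   - It sets out from 13, which is silylated (TBSOTf, 2,6-lutidine, CH2Cl2, −78 °C) to (2S)-3-[5,7-bis(methoxymethoxy)-2-methyl-4-oxochromen-8-yl]-2-(tert-butyldimethylsilyloxy)-N-methyl-N-(trimethylsilylmethyl)but-3-en-1-amine F1.
   - The same photoredox/thiol conditions should close the ring to 8-[(3S,4R)-3-(tert-butyldimethylsilyloxy)-1-methylpiperidin-4-yl]-5,7-bis(methoxymethoxy)-2-methylchromen-4-one F2.
   - Bu4NF in THF frees 8-[(3S,4R)-3-hydroxy-1-methylpiperidin-4-yl]-5,7-bis(methoxymethoxy)-2-methylchromen-4-one F3.
   - Acylation with 14 (Et3N, DMAP, CH2Cl2) comes back to the route at 16.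

2. Step 9 (Stille coupling). Transmetalation between a 1-substituted vinylstannane and a di-ortho-substituted aryl iodide may be slow, so protodestannylation or homocoupling could take over. The fallback replaces tin by boron and skips step 5.
   - It sets out from 6, which undergoes copper-catalysed α-selective protoboration (B2pin2, CuCl(SIMes), NaOt-Bu cat., MeOH, THF, −50 to −15 °C) to (2S)-1-[methyl(trimethylsilylmethyl)amino]-3-(4,4,5,5-tetramethyl-1,3,2-dioxaborolan-2-yl)but-3-en-2-ol F4.
   - Suzuki–Miyaura coupling of this boronate with 12 (Pd(OAc)2, SPhos, K3PO4, dioxane/H2O, 60 °C) comes back at 13.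

3. Step 3 (asymmetric transfer hydrogenation). The basic amine next to the ketone could erode the enantioselectivity, or the amino ynone could decompose by amine–ynone addition before it is reduced. The fallback takes the stereocentre from the chiral pool and bypasses steps 1–4.
   - (R)-2,2-dimethyl-1,3-dioxolane-4-carbaldehyde F5 is homologated with the Ohira–Bestmann reagent (K2CO3, MeOH) to (4S)-4-ethynyl-2,2-dimethyl-1,3-dioxolane F6.
   - Acidic methanolysis gives (2S)-but-3-yne-1,2-diol F7.
   - Tin-catalysed primary tosylation (TsCl, Bu2SnO cat., Et3N, CH2Cl2) gives (2S)-2-hydroxybut-3-yn-1-yl 4-methylbenzenesulfonate F8.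
   - The route sets out from amine 1, which displaces the tosylate (K2CO3, MeCN, 60 °C, by way of the terminal epoxide) and comes back at 6.

Further compounds
F1 | step 11 | (2S)-3-[5,7-bis(methoxymethoxy)-2-methyl-4-oxochromen-8-yl]-2-(tert-butyldimethylsilyloxy)-N-methyl-N-(trimethylsilylmethyl)but-3-en-1-amine | C[Si](C)(C)CN(C)C[C@@H](O[Si](C)(C)C(C)(C)C)C(=C)c1c(OCOC)cc(OCOC)c2c(=O)cc(C)oc12
F2 | step 11 | 8-[(3S,4R)-3-(tert-butyldimethylsilyloxy)-1-methylpiperidin-4-yl]-5,7-bis(methoxymethoxy)-2-methylchromen-4-one | CC(C)(C)[Si](C)(C)O[C@@H]1CN(C)CC[C@@H]1c1c(OCOC)cc(OCOC)c2c(=O)cc(C)oc12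
F3 | step 11 | 8-[(3S,4R)-3-hydroxy-1-methylpiperidin-4-yl]-5,7-bis(methoxymethoxy)-2-methylchromen-4-one | O[C@@H]1CN(C)CC[C@@H]1c1c(OCOC)cc(OCOC)c2c(=O)cc(C)oc12
F4 | step 9 | (2S)-1-[methyl(trimethylsilylmethyl)amino]-3-(4,4,5,5-tetramethyl-1,3,2-dioxaborolan-2-yl)but-3-en-2-ol | C[Si](C)(C)CN(C)C[C@@H](O)C(=C)B1OC(C)(C)C(C)(C)O1
F5 | step 3 | (R)-2,2-dimethyl-1,3-dioxolane-4-carbaldehyde | O=C[C@H]1COC(C)(C)O1
F6 | step 3 | (4S)-4-ethynyl-2,2-dimethyl-1,3-dioxolane | C#C[C@H]1COC(C)(C)O1
F7 | step 3 | (2S)-but-3-yne-1,2-diol | C#C[C@H](O)CO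
F8 | step 3 | (2S)-2-hydroxybut-3-yn-1-yl 4-methylbenzenesulfonate | C#C[C@H](O)COS(=O)(=O)c1ccc(C)cc1
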